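**Plan**
- Retrosynthesis: the seven benzyl-type ethers are removed first, then ring C is opened at the aryl ether bond O1–C8a. The acyclic triad is cut at C2–ring B and at C4–ring A, the C3/C4 oxygenation is traced to an E-allylic alcohol, and the chain is cut from ring D (Heck) and at the stilbene C=C (HWE).
- Forward: rings D and E are joined by olefination, the C2–C4 chain is attached to ring D, ring A is delivered to C4 and ring B to C2, ring C is closed last, and the phenols are unmasked.
- Stereochemistry: C3 and C4 come from Sharpless epoxidation with L-(+)-diethyl tartrate and invertive benzylic opening of the trans-epoxide; C2 comes from chelation-controlled aryl Grignard addition to the α-alkoxy aldehyde.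
- Enabling feature: O1 links C2 to the aromatic carbon C8a of ring A, so ring C can be closed by O-arylation of the C2 hydroxyl with an ortho-bromide on ring A, without touching any bond to C2, C3 or C4.

Key step: step 13

Remark: the SMILES is read as (2R,3R,4R), i.e. 2,3-cis-3,4-trans (ring B and O3 on one face of ring C, ring D on the other); 1, 3, 6, 10 and 17 are taken as purchasable. Ring D carries the finished stilbene (not a masked aldehyde) through the key step, and O3 is protected as a PMB ether.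

Abbreviations: Bn = benzyl; PMB = 4-methoxybenzyl; ArA = 4-(benzyloxy)-2-bromophenyl; ArB = 4-(benzyloxy)phenyl; ArDE = 2,4-bis(benzyloxy)-6-[(E)-3,4-bis(benzyloxy)styryl]phenyl.

**Step 1**
Reactants: 1 3,4-bis(benzyloxy)benzyl chloride
Product: 2 diethyl [3,4-bis(benzyloxy)benzyl]phosphonate
Conditions: P(OEt)3 (neat), Bu4NI (cat.), 130 °C
Reagents that add atoms: triethyl phosphite, CCOP(OCC)OCC
Why: Michaelis–Arbuzov reaction, in which phosphorus displaces the benzylic chloride and chloride dealkylates the phosphonium ion, with the aryl benzyl ethers inert.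

**Step 2**
Reactants: 3 3,5-bis(benzyloxy)benzaldehyde
Product: 4 3,5-bis(benzyloxy)-2-bromobenzaldehyde
Conditions: NBS, MeCN, 0 °C → rt
Reagents that add atoms: N-bromosuccinimide, O=C1CCC(=O)N1Br
Why: Electrophilic aromatic bromination, which on 3,5-dialkoxybenzaldehydes goes to C2 (ortho to one ether, para to the other) and not to the more crowded C4 between the two ethers.

**Step 3**
Reactants: 4 3,5-bis(benzyloxy)-2-bromobenzaldehyde; 2 diethyl [3,4-bis(benzyloxy)benzyl]phosphonate
Product: 5 (E)-1,5-bis(benzyloxy)-2-bromo-3-[3,4-bis(benzyloxy)styryl]benzene (ArDE–Br)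
Conditions: KOtBu, THF, 0 °C → rt
Reagents that add atoms: none
Why: Horner–Wadsworth–Emmons olefination of a non-enolisable aldehyde with a benzylphosphonate anion, which should give the E-stilbene.

**Step 4**
Reactants: 5 ArDE–Br; 6 ethyl acrylate
Product: 7 ethyl (E)-3-(ArDE)acrylate
Conditions: Pd(P(tBu)3)2 (cat.), Cy2NMe, dioxane, 100 °C
Reagents that add atoms: none
Why: Mizoroki–Heck reaction; the bulky electron-rich phosphine allows oxidative addition at the hindered, electron-rich C–Br bond, syn-insertion and syn-β-hydride elimination give the E-cinnamate, and the 1,2-diaryl alkene does not compete.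

**Step 5**
Reactants: 7 ethyl (E)-3-(ArDE)acrylate
Product: 8 (E)-3-(ArDE)prop-2-en-1-ol
Conditions: iBu2AlH, CH2Cl2, −78 °C; aq. potassium sodium tartrate
Reagents that add atoms: none
Why: 1,2-Reduction of the unsaturated ester by the aluminium hydride at low temperature gives the allylic alcohol and leaves both alkenes and the aryl ethers alone.

**Step 6**
Reactants: 8 (E)-3-(ArDE)prop-2-en-1-ol
Product: 9 [(2S,3S)-3-(ArDE)oxiran-2-yl]methanol
Conditions: Ti(OiPr)4 (cat.), L-(+)-diethyl tartrate (cat.), tBuOOH, 4 Å MS, CH2Cl2, −20 °C; aq. NaOH/NaCl work-up at 0 °C, used without chromatography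
Reagents that add atoms: tert-butyl hydroperoxide, CC(C)(C)OO
Why: Sharpless asymmetric epoxidation; the titanium tartrate binds the allylic hydroxyl and delivers oxygen to one face of the E-alkene (L-(+)-tartrate gives the 2S,3S trans-epoxide), which sets both epoxide carbons under reagent control, while the stilbene has no directing hydroxyl and stays untouched.

**Step 7**
Reactants: 10 1-(benzyloxy)-3-bromobenzene
Product: 11 4-(benzyloxy)-2-bromo-1-iodobenzene
Conditions: NIS, CF3CO2H (cat.), MeCN, rt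
Reagents that add atoms: N-iodosuccinimide, O=C1CCC(=O)N1I
Why: Electrophilic aromatic iodination with acid-activated NIS, directed para to the benzyloxy group as for 3-bromoanisole.

**Step 8**
Reactants: 11 4-(benzyloxy)-2-bromo-1-iodobenzene; 9 [(2S,3S)-3-(ArDE)oxiran-2-yl]methanol
Product: 13 (2R,3S)-3-(ArA)-3-(ArDE)propane-1,2-diol, via arylmagnesium chloride 12 (not isolated)
Conditions: 11 (3 equiv), iPrMgCl·LiCl, THF, −40 °C; then CuI (cat.), 9, −40 → −20 °C; aq. NH4Cl
Reagents that add atoms: none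
Why: Iodine–magnesium exchange takes the C–I bond only and is kept cold so the ortho-bromoaryl metal does not collapse to an aryne, and the copper-catalysed Grignard opening of the 3-aryl-2,3-epoxy alcohol occurs at the benzylic carbon with inversion (SN2), which fixes the diarylmethine centre (later C4) relative to the untouched carbinol carbon (later C3).

**Step 9**
Reactants: 13 (2R,3S)-3-(ArA)-3-(ArDE)propane-1,2-diol
Product: 14 (4R)-4-[(S)-(ArA)(ArDE)methyl]-2-(4-methoxyphenyl)-1,3-dioxolane (both epimers at the acetal carbon)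
Conditions: 4-MeOC6H4CH(OMe)2, PPTS (cat.), 4 Å MS, CH2Cl2, rt
Reagents that add atoms: 4-methoxybenzaldehyde dimethyl acetal, COC(OC)c1ccc(OC)cc1
Why: Acid-catalysed transacetalisation gives the five-membered anisylidene acetal of the 1,2-diol; the new acetal centre is of no consequence because both epimers converge in step 10.

**Step 10**
Reactants: 14 anisylidene acetal
Product: 15 (2R,3S)-3-(ArA)-3-(ArDE)-2-[(4-methoxybenzyl)oxy]propan-1-ol
Conditions: iBu2AlH, CH2Cl2, −78 → 0 °C; aq. potassium sodium tartrate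
Reagents that add atoms: none
Why: Regioselective reductive opening of the arylidene acetal; aluminium binds the less hindered primary oxygen, that C–O bond breaks and hydride is delivered to the oxocarbenium ion, so the PMB group stays on the secondary oxygen next to the bulky diarylmethyl group.

**Step 11**
Reactants: 15 primary alcohol
Product: 16 (2R,3S)-3-(ArA)-3-(ArDE)-2-[(4-methoxybenzyl)oxy]propanal
Conditions: Dess–Martin periodinane, NaHCO3, CH2Cl2, 0 °C → rt; used crude
Reagents that add atoms: none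
Why: Dess–Martin oxidation under buffered, non-basic conditions gives the α-alkoxy aldehyde without epimerising the α-centre.

**Step 12**
Reactants: 17 1-(benzyloxy)-4-bromobenzene; 16 α-PMB-oxy aldehyde
Product: 19 (1R,2R,3S)-3-(ArA)-1-(ArB)-3-(ArDE)-2-[(4-methoxybenzyl)oxy]propan-1-ol, via [4-(benzyloxy)phenyl]magnesium bromide 18 (not isolated)
Conditions: 17, Mg, THF (concentrated); 16, MgBr2·OEt2, CH2Cl2, −78 °C, then 18, −78 → −40 °C; aq. NH4Cl
Reagents that add atoms: none
Why: Cram-chelate-controlled Grignard addition; magnesium bridges the carbonyl oxygen and the α-PMB ether oxygen, and the aryl group attacks the face of the five-membered chelate away from the diarylmethyl substituent, which should give the syn (1R) carbinol.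

**Step 13**
Reactants: 19 syn-1,2-diol 2-PMB ether
Product: 20 (2R,3R,4R)-7-(benzyloxy)-2-[4-(benzyloxy)phenyl]-4-(ArDE)-3-[(4-methoxybenzyl)oxy]chromane
Conditions: CuI (20 mol %), 1,10-phenanthroline (40 mol %), Cs2CO3, toluene (degassed), 110 °C
Reagents that add atoms: none
Why: Cs2CO3 deprotonates the C2 hydroxyl and the alkoxide binds phenanthroline-ligated monovalent copper; oxidative addition of the ortho C8a–Br bond and C–O reductive elimination from the aryl(alkoxo) trivalent copper species form O1–C8a. The closest known reaction type is the intramolecular Ullmann-type (copper-catalysed) O-arylation of secondary alcohols by ortho-bromoarenes, as used for chromans and flavans. Ring C closes as a six-membered aryl ether in a 6-exo sense (the breaking C–Br bond lies outside the new ring) through a seven-membered cupracycle. No stereocentre is created and no bond to C2, C3 or C4 is broken, so the syn C2/C3 relation and the epoxide-derived C3/C4 relation of 19 become 2,3-cis-3,4-trans. The step needs O-arylation by the C2 hydroxyl alone, without oxidation or epimerisation: O3 is blocked as its PMB ether, so the five-membered dihydrobenzofuran cannot form, and copper alkoxides, unlike palladium alkoxides, do not readily lose a β-hydride, which protects the benzylic carbinol.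

**Step 14**
Reactants: 20 fully protected flavan
Product: 21 (2R,3R,4R)-4-[2,4-dihydroxy-6-[(E)-3,4-dihydroxystyryl]phenyl]-2-(4-hydroxyphenyl)chromane-3,7-diol (target)
Conditions: BCl3, C6HMe5 (excess), CH2Cl2, −78 °C; then MeOH; subdued light
Reagents that add atoms: none
Why: Lewis-acid dealkylation with a non-basic cation scavenger; BCl3 activates the six aryl benzyl ethers and the more labile PMB ether at −78 °C, pentamethylbenzene traps the benzyl cations by Friedel–Crafts alkylation, and the low temperature is meant to spare the stilbene and the benzylic C2–O1 ether, as in debenzylations of stilbene-bearing 2-aryl-dihydrobenzofurans.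

**Compound list**
1 | 3,4-bis(benzyloxy)benzyl chloride | ClCc1ccc(OCc2ccccc2)c(OCc2ccccc2)c1 | starting material
2 | diethyl [3,4-bis(benzyloxy)benzyl]phosphonate | CCOP(=O)(OCC)Cc1ccc(OCc2ccccc2)c(OCc2ccccc2)c1 | intermediate
3 | 3,5-bis(benzyloxy)benzaldehyde | O=Cc1cc(OCc2ccccc2)cc(OCc2ccccc2)c1 | starting material
4 | 3,5-bis(benzyloxy)-2-bromobenzaldehyde | O=Cc1cc(OCc2ccccc2)cc(OCc2ccccc2)c1Br | intermediate
5 | (E)-1,5-bis(benzyloxy)-2-bromo-3-[3,4-bis(benzyloxy)styryl]benzene | Brc1c(OCc2ccccc2)cc(OCc2ccccc2)cc1/C=C/c1ccc(OCc2ccccc2)c(OCc2ccccc2)c1 | intermediate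
6 | ethyl acrylate | C=CC(=O)OCC | starting material
7 | ethyl (E)-3-(ArDE)acrylate | CCOC(=O)/C=C/c1c(OCc2ccccc2)cc(OCc2ccccc2)cc1/C=C/c1ccc(OCc2ccccc2)c(OCc2ccccc2)c1 | intermediate
8 | (E)-3-(ArDE)prop-2-en-1-ol | OC/C=C/c1c(OCc2ccccc2)cc(OCc2ccccc2)cc1/C=C/c1ccc(OCc2ccccc2)c(OCc2ccccc2)c1 | intermediate
9 | [(2S,3S)-3-(ArDE)oxiran-2-yl]methanol | OC[C@@H]1O[C@H]1c1c(OCc2ccccc2)cc(OCc2ccccc2)cc1/C=C/c1ccc(OCc2ccccc2)c(OCc2ccccc2)c1 | intermediate
10 | 1-(benzyloxy)-3-bromobenzene | Brc1cccc(OCc2ccccc2)c1 | starting material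
11 | 4-(benzyloxy)-2-bromo-1-iodobenzene | Ic1ccc(OCc2ccccc2)cc1Br | intermediate
12 | [4-(benzyloxy)-2-bromophenyl]magnesium chloride (LiCl complex) | Cl[Mg]c1ccc(OCc2ccccc2)cc1Br | intermediate (not isolated)
13 | (2R,3S)-3-(ArA)-3-(ArDE)propane-1,2-diol | OC[C@H](O)[C@H](c1ccc(OCc2ccccc2)cc1Br)c1c(OCc2ccccc2)cc(OCc2ccccc2)cc1/C=C/c1ccc(OCc2ccccc2)c(OCc2ccccc2)c1 | intermediate
14 | (4R)-4-[(S)-(ArA)(ArDE)methyl]-2-(4-methoxyphenyl)-1,3-dioxolane, acetal epimers | COc1ccc(cc1)C1OC[C@H](O1)[C@H](c1ccc(OCc2ccccc2)cc1Br)c1c(OCc2ccccc2)cc(OCc2ccccc2)cc1/C=C/c1ccc(OCc2ccccc2)c(OCc2ccccc2)c1 | intermediate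
15 | (2R,3S)-3-(ArA)-3-(ArDE)-2-[(4-methoxybenzyl)oxy]propan-1-ol | OC[C@H](OCc1ccc(OC)cc1)[C@H](c1ccc(OCc2ccccc2)cc1Br)c1c(OCc2ccccc2)cc(OCc2ccccc2)cc1/C=C/c1ccc(OCc2ccccc2)c(OCc2ccccc2)c1 | intermediate
16 | (2R,3S)-3-(ArA)-3-(ArDE)-2-[(4-methoxybenzyl)oxy]propanal | O=C[C@H](OCc1ccc(OC)cc1)[C@H](c1ccc(OCc2ccccc2)cc1Br)c1c(OCc2ccccc2)cc(OCc2ccccc2)cc1/C=C/c1ccc(OCc2ccccc2)c(OCc2ccccc2)c1 | intermediate
17 | 1-(benzyloxy)-4-bromobenzene | Brc1ccc(OCc2ccccc2)cc1 | starting material
18 | [4-(benzyloxy)phenyl]magnesium bromide | Br[Mg]c1ccc(OCc2ccccc2)cc1 | intermediate (not isolated)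
19 | (1R,2R,3S)-3-(ArA)-1-(ArB)-3-(ArDE)-2-[(4-methoxybenzyl)oxy]propan-1-ol | c1ccccc1COc1ccc(cc1)[C@@H](O)[C@H](OCc1ccc(OC)cc1)[C@H](c1ccc(OCc2ccccc2)cc1Br)c1c(OCc2ccccc2)cc(OCc2ccccc2)cc1/C=C/c1ccc(OCc2ccccc2)c(OCc2ccccc2)c1 | intermediate (key-step precursor)
20 | (2R,3R,4R)-7-(benzyloxy)-2-[4-(benzyloxy)phenyl]-4-(ArDE)-3-[(4-methoxybenzyl)oxy]chromane | c1ccccc1COc1ccc(cc1)[C@H]1Oc2cc(OCc3ccccc3)ccc2[C@H](c2c(OCc3ccccc3)cc(OCc3ccccc3)cc2/C=C/c2ccc(OCc3ccccc3)c(OCc3ccccc3)c2)[C@H]1OCc1ccc(OC)cc1 | intermediate (key-step product)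
21 | (2R,3R,4R)-4-[2,4-dihydroxy-6-[(E)-3,4-dihydroxystyryl]phenyl]-2-(4-hydroxyphenyl)chromane-3,7-diol | Oc1ccc([C@H]2Oc3cc(O)ccc3[C@H](c3c(O)cc(O)cc3/C=C/c3ccc(O)c(O)c3)[C@H]2O)cc1 | target

**Step count**
Total: 14 steps. Longest linear sequence: 12 steps (3 → 4 → 5 → 7 → 8 → 9 → 13 → 14 → 15 → 16 → 19 → 20 → 21).

**Steps most likely to fail**

Step 8 (opening of 9 by 12). The electron-rich epoxide may ionise at the benzylic carbon before the aryl group arrives, which would erode the inversion and open a path to rearrangement, and the ortho-bromoaryl metal may lose magnesium halide to give an aryne. The fallback sets out from 7 (with 11 as the aryl source) and comes back at 13, making the C4–ring A bond by conjugate addition and oxygenating C3 afterwards.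
- Iodide 11 is converted (iPrMgCl·LiCl, −40 °C; B(OMe)3; aq. HCl) into [4-(benzyloxy)-2-bromophenyl]boronic acid F1.
- Hayashi–Miyaura addition of the boronic acid to cinnamate 7 (Rh(acac)(C2H4)2, BINAP, dioxane/H2O, 100 °C; the ligand antipode that gives the 3S ester is fixed on a model cinnamate) gives ethyl (3S)-3-(ArA)-3-(ArDE)propanoate F2.
- iBu2AlH at −78 °C gives (3S)-3-(ArA)-3-(ArDE)propanal F3.
- L-Proline-catalysed α-aminoxylation with nitrosobenzene, followed by NaBH4 in the same flask, sets C3 under catalyst control and gives (2R,3S)-2-(anilinooxy)-3-(ArA)-3-(ArDE)propan-1-ol F4.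
- N–O cleavage (CuSO4 cat., MeOH) gives diol 13.

Step 13 (ring closure). Oxidative addition at the crowded C8a–Br bond may be slow, so that protodebromination or oxidation of the benzylic carbinol overtakes C–O bond formation. The fallback sets out from 19 and comes back at 20, with the polarity at C8a inverted. Miyaura borylation (PdCl2(dppf), B2pin2, KOAc, dioxane, 90 °C) gives the aryl pinacol boronate of 19 (bromine replaced by the dioxaborolane) F5. An intramolecular Chan–Lam–Evans etherification (Cu(OAc)2, pyridine, 4 Å MS, air, CH2Cl2, rt) then forms the same O1–C8a bond oxidatively.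

Step 12 (Grignard addition). Addition through the non-chelated aldehyde (Felkin–Anh pathway, favoured by THF from the Grignard solution) may erode the syn selectivity. The fallback sets out from 16 and comes back at 19, setting C2 by reagent-controlled reduction.
- Aldehyde 16 is treated with 18 in THF without additive to give the C1-epimeric mixture of 3-(ArA)-1-(ArB)-3-(ArDE)-2-[(4-methoxybenzyl)oxy]propan-1-ols F6.
- Dess–Martin oxidation gives (2R,3S)-3-(ArA)-1-(ArB)-3-(ArDE)-2-[(4-methoxybenzyl)oxy]propan-1-one F7.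
- Reduction with BH3·SMe2 and (R)-Me-CBS oxazaborolidine, with the aryl ring as the large group, gives the 1R carbinol 19.

**Further compounds**
F1 | step 8 | [4-(benzyloxy)-2-bromophenyl]boronic acid | OB(O)c1ccc(OCc2ccccc2)cc1Br
F2 | step 8 | ethyl (3S)-3-(ArA)-3-(ArDE)propanoate | CCOC(=O)C[C@H](c1ccc(OCc2ccccc2)cc1Br)c1c(OCc2ccccc2)cc(OCc2ccccc2)cc1/C=C/c1ccc(OCc2ccccc2)c(OCc2ccccc2)c1
F3 | step 8 | (3S)-3-(ArA)-3-(ArDE)propanal | O=CC[C@H](c1ccc(OCc2ccccc2)cc1Br)c1c(OCc2ccccc2)cc(OCc2ccccc2)cc1/C=C/c1ccc(OCc2ccccc2)c(OCc2ccccc2)c1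
F4 | step 8 | (2R,3S)-2-(anilinooxy)-3-(ArA)-3-(ArDE)propan-1-ol | OC[C@H](ONc1ccccc1)[C@H](c1ccc(OCc2ccccc2)cc1Br)c1c(OCc2ccccc2)cc(OCc2ccccc2)cc1/C=C/c1ccc(OCc2ccccc2)c(OCc2ccccc2)c1
F5 | step 13 | aryl pinacol boronate of 19 (Br replaced by 4,4,5,5-tetramethyl-1,3,2-dioxaborolan-2-yl) | c1ccccc1COc1ccc(cc1)[C@@H](O)[C@H](OCc1ccc(OC)cc1)[C@H](c1ccc(OCc2ccccc2)cc1B1OC(C)(C)C(C)(C)O1)c1c(OCc2ccccc2)cc(OCc2ccccc2)cc1/C=C/c1ccc(OCc2ccccc2)c(OCc2ccccc2)c1
F6 | step 12 | C1-epimeric 3-(ArA)-1-(ArB)-3-(ArDE)-2-[(4-methoxybenzyl)oxy]propan-1-ols | c1ccccc1COc1ccc(cc1)C(O)[C@H](OCc1ccc(OC)cc1)[C@H](c1ccc(OCc2ccccc2)cc1Br)c1c(OCc2ccccc2)cc(OCc2ccccc2)cc1/C=C/c1ccc(OCc2ccccc2)c(OCc2ccccc2)c1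
F7 | step 12 | (2R,3S)-3-(ArA)-1-(ArB)-3-(ArDE)-2-[(4-methoxybenzyl)oxy]propan-1-one | c1ccccc1COc1ccc(cc1)C(=O)[C@H](OCc1ccc(OC)cc1)[C@H](c1ccc(OCc2ccccc2)cc1Br)c1c(OCc2ccccc2)cc(OCc2ccccc2)cc1/C=C/c1ccc(OCc2ccccc2)c(OCc2ccccc2)c1
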